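**Retrosynthetic overview**
- The target is a 6,7-cis-fused α-methylene-γ-butyrolactone on a ten-membered carbocycle; the endgame is desilylation ⇐ C8 angeloylation ⇐ C3 oxidation.
- The ten-membered ring is formed second, by intramolecular Nozaki–Hiyama–Kishi closure of C3–C4 (Z-alkenyl iodide onto a C3 aldehyde).
- The lactone ring is formed first, together with the C6–C7 bond: intermolecular indium Barbier allylation of a (Z)-β-iodo enal (C4–C6, C15) with a (Z)-2-(bromomethyl)enoate (C1–C3, C7–C14), then lactonisation. C6 and C7 are set here under control of C8.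
- The bromide comes from (R)-linalool (C10), via hydroformylation, L-proline α-aminoxylation (C8) and Morita–Baylis–Hillman/SN2′ bromination; the enal comes from but-2-yne-1,4-diol.

Assumption: the target is made in the open 3-oxo/10-hydroxy form of the given SMILES (a 3,10-hemiketal, if it forms, is a ring–chain tautomer of the same compound).

Position numbers are those of germacranolides: C1–C10 ring, C11–C13 lactone unit, C14 = methyl on C10, C15 = CH2O on C4. TBS = tert-butyldimethylsilyl, TES = triethylsilyl, TBDPS = tert-butyldiphenylsilyl, PMB = 4-methoxybenzyl. The stereochemical outcome of step 14 rests on a transition-state model, not on a known result for this substrate.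

**Route**

Step 1
Reactants: 1 (R)-(−)-linalool, (3R)-3,7-dimethylocta-1,6-dien-3-ol
Product: 2 (3R)-3-(TBS-oxy)-3,7-dimethylocta-1,6-diene
Conditions: TBSOTf, 2,6-lutidine, CH2Cl2, 0 °C → rt
Reagents that add atoms: tert-butyldimethylsilyl trifluoromethanesulfonate, CC(C)(C)[Si](C)(C)OS(=O)(=O)C(F)(F)F
Why: Silylation of the hindered tertiary allylic alcohol with the silyl triflate is fast and non-ionising, and the robust tertiary TBS ether masks O10 until the last step while C10 is untouched.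

Step 2
Reactants: 2 (3R)-3-(TBS-oxy)-3,7-dimethylocta-1,6-diene
Product: 4 (4R)-4-(TBS-oxy)-4-methylhex-5-en-1-ol, via silyloxy aldehyde 3 (not isolated)
Conditions: O3, CH2Cl2/MeOH (4:1), −78 °C, Sudan Red 7B end point; then NaBH4, −78 °C → rt
Reagents that add atoms: ozone, [O-][O+]=O
Why: Chemoselective ozonolysis, because the electron-rich trisubstituted alkene reacts far faster than the hindered vinyl group, so one equivalent of ozone cleaves only C3=C(CH3)2 and NaBH4 reduces the aldehyde to the primary alcohol.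

Step 3
Reactants: 4 (4R)-4-(TBS-oxy)-4-methylhex-5-en-1-ol
Product: 5 (3R)-3-(TBS-oxy)-6-(PMB-oxy)-3-methylhex-1-ene
Conditions: NaH, 4-methoxybenzyl chloride, Bu4NI (cat.), THF/DMF, 0 °C → rt
Reagents that add atoms: 4-methoxybenzyl chloride, COc1ccc(CCl)cc1
Why: Williamson etherification of the only free (primary) hydroxyl gives a PMB ether that survives every step until its oxidative removal.

Step 4
Reactants: 5 (3R)-3-(TBS-oxy)-6-(PMB-oxy)-3-methylhex-1-ene
Product: 6 (4R)-4-(TBS-oxy)-7-(PMB-oxy)-4-methylheptanal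
Conditions: Rh(acac)(CO)2 (1 mol %), Xantphos (2 mol %), CO/H2 (1:1, 10 bar), toluene, 80 °C
Reagents that add atoms: carbon monoxide, [C-]#[O+]
Why: Rhodium-catalysed hydroformylation of a monosubstituted alkene next to a quaternary carbon is essentially linear-selective (no branched insertion, no isomerisation possible) and adds C7 as the aldehyde.

Step 5
Reactants: 6 (4R)-4-(TBS-oxy)-7-(PMB-oxy)-4-methylheptanal
Product: 8 (2R,4R)-2-(anilinooxy)-4-(TBS-oxy)-7-(PMB-oxy)-4-methylheptan-1-ol, via aminooxy aldehyde 7 (not isolated)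
Conditions: PhNO (1.0 equiv), L-proline (25 mol %), DMSO, rt, 30 min; then NaBH4, MeOH, 0 °C
Reagents that add atoms: nitrosobenzene, O=Nc1ccccc1
Why: Proline-catalysed α-aminoxylation (enamine catalysis), in which the L-proline enamine attacks the acid-activated nitroso oxygen on one face only and so sets C8 as R under catalyst control, independent of the remote C10 centre, before NaBH4 traps the labile aldehyde.

Step 6
Reactants: 8 (2R,4R)-2-(anilinooxy)-4-(TBS-oxy)-7-(PMB-oxy)-4-methylheptan-1-ol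
Product: 9 (2R,4R)-4-(TBS-oxy)-7-(PMB-oxy)-4-methylheptane-1,2-diol
Conditions: Zn dust, AcOH/EtOH (1:3), rt
Reagents that add atoms: none
Why: Reductive N–O cleavage by zinc in acetic acid frees the C8 hydroxyl without touching the silyl or PMB ethers or the C8 configuration.

Step 7
Reactants: 9 (2R,4R)-4-(TBS-oxy)-7-(PMB-oxy)-4-methylheptane-1,2-diol
Product: 10 (2R,4R)-4-(TBS-oxy)-7-(PMB-oxy)-4-methyl-1,2-bis(TES-oxy)heptane
Conditions: TESCl (2.5 equiv), imidazole, DMF, 0 °C → rt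
Reagents that add atoms: chlorotriethylsilane, CC[Si](Cl)(CC)CC
Why: Exhaustive silylation protects both hydroxyls, and the secondary TES ether becomes the bulky, non-chelating O8 group needed in step 14 that can later be removed beside TBS and TBDPS ethers.

Step 8
Reactants: 10 (2R,4R)-4-(TBS-oxy)-7-(PMB-oxy)-4-methyl-1,2-bis(TES-oxy)heptane
Product: 11 (2R,4R)-4-(TBS-oxy)-7-(PMB-oxy)-4-methyl-2-(TES-oxy)heptanal
Conditions: (COCl)2, DMSO, CH2Cl2, −78 → −35 °C; then Et3N, −78 → 0 °C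
Reagents that add atoms: none
Why: Swern conditions oxidise a primary triethylsilyl ether directly to the aldehyde (desilylative Swern oxidation) while secondary TES, tertiary TBS and PMB ethers are inert, and the cold protocol does not epimerise the α-silyloxy aldehyde.

Step 9
Reactants: 11 (2R,4R)-4-(TBS-oxy)-7-(PMB-oxy)-4-methyl-2-(TES-oxy)heptanal; 12 methyl acrylate
Product: 13 methyl (4R,6R)-6-(TBS-oxy)-3-hydroxy-9-(PMB-oxy)-6-methyl-2-methylidene-4-(TES-oxy)nonanoate (both C3 epimers)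
Conditions: DABCO (1.0 equiv), methyl acrylate (10 equiv, neat), rt, 3–5 d
Reagents that add atoms: none
Why: Morita–Baylis–Hillman reaction, for which α-oxygenated aldehydes are activated acceptors of the amine–acrylate zwitterion, and the new carbinol centre (C7) is irrelevant because it is erased in step 10.

Step 10
Reactants: 13 methyl (4R,6R)-6-(TBS-oxy)-3-hydroxy-9-(PMB-oxy)-6-methyl-2-methylidene-4-(TES-oxy)nonanoate
Product: 14 methyl (2Z,4R,6R)-2-(bromomethyl)-6-(TBS-oxy)-9-(PMB-oxy)-6-methyl-4-(TES-oxy)non-2-enoate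
Conditions: NBS, Me2S, CH2Cl2, 0 °C → rt
Reagents that add atoms: N-bromosuccinimide, O=C1CCC(=O)N1Br
Why: SN2′ bromination of the Baylis–Hillman alcohol through its alkoxysulfonium salt gives the conjugated trisubstituted allylic bromide under thermodynamic control, with the C8 chain cis to CH2Br (Z).

Step 11
Reactants: 15 but-2-yne-1,4-diol
Product: 16 4-(TBDPS-oxy)but-2-yn-1-ol
Conditions: 15 (3 equiv), TBDPSCl (1 equiv), imidazole, DMF, 0 °C → rt
Reagents that add atoms: tert-butyl(chloro)diphenylsilane, CC(C)(C)[Si](Cl)(c1ccccc1)c1ccccc1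
Why: Statistical monosilylation of the cheap symmetrical diol used in excess, with TBDPS chosen because it survives every later acidic and oxidative step.

Step 12
Reactants: 16 4-(TBDPS-oxy)but-2-yn-1-ol
Product: 18 (2Z)-4-(TBDPS-oxy)-3-iodobut-2-en-1-ol, via cyclic alkenylaluminate 17 (not isolated)
Conditions: NaAlH2(OCH2CH2OMe)2 (1.5 equiv), THF, 0 °C; then I2, THF, −78 → 0 °C
Reagents that add atoms: iodine, II
Why: Hydroxyl-directed trans-hydroalumination of the propargylic alcohol puts aluminium on the distal alkyne carbon in a five-membered alanate, and iodinolysis with retention gives the (Z)-3-iodo allylic alcohol regio- and stereospecifically.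

Step 13
Reactants: 18 (2Z)-4-(TBDPS-oxy)-3-iodobut-2-en-1-ol
Product: 19 (2Z)-4-(TBDPS-oxy)-3-iodobut-2-enal
Conditions: activated MnO2 (15 equiv), CH2Cl2, rt
Reagents that add atoms: none
Why: Allylic oxidation with MnO2 is neutral and does not isomerise the (Z)-β-iodo enal.

Step 14
Reactants: 14 methyl (2Z,4R,6R)-2-(bromomethyl)-6-(TBS-oxy)-9-(PMB-oxy)-6-methyl-4-(TES-oxy)non-2-enoate; 19 (2Z)-4-(TBDPS-oxy)-3-iodobut-2-enal
Product: 21 (4S,5R)-4-[(1R,3R)-3-(TBS-oxy)-6-(PMB-oxy)-3-methyl-1-(TES-oxy)hexyl]-5-[(1Z)-3-(TBDPS-oxy)-2-iodoprop-1-en-1-yl]-3-methylidenedihydrofuran-2(3H)-one (4,5-cis), via syn hydroxy ester 20 (not isolated)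
Conditions: In powder (1.5 equiv), 19 (1.5 equiv), DMF, rt; aq. NaHCO3 work-up; then PPTS (10 mol %), CH2Cl2, rt
Reagents that add atoms: none
Why: Barbier-type carbonyl allylation (SE2′) through a closed chair transition state, in which the Z-configured allylindium carries the C8 chain axially and the aldehyde substituent equatorially to give the 6,7-syn adduct and hence the cis-lactone, while C8 directs the face at C7 (H8 over the ring to avoid A(1,3) strain, C9 chain anti to the forming bond, silyloxy group outside), and acid then lactonises the hydroxy ester.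

Step 15
Reactants: 21 PMB-protected cis-lactone (name as in step 14)
Product: 22 (4S,5R)-4-[(1R,3R)-3-(TBS-oxy)-6-hydroxy-3-methyl-1-(TES-oxy)hexyl]-5-[(1Z)-3-(TBDPS-oxy)-2-iodoprop-1-en-1-yl]-3-methylidenedihydrofuran-2(3H)-one
Conditions: DDQ, CH2Cl2/pH 7 buffer (10:1), 0 °C → rt
Reagents that add atoms: none
Why: Oxidative PMB cleavage with DDQ is neutral and leaves the silyl ethers, the alkenyl iodide and the methylene lactone untouched.

Step 16
Reactants: 22 C3 alcohol (name as in step 15)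
Product: 23 (4S,5R)-4-[(1R,3R)-3-(TBS-oxy)-3-methyl-6-oxo-1-(TES-oxy)hexyl]-5-[(1Z)-3-(TBDPS-oxy)-2-iodoprop-1-en-1-yl]-3-methylidenedihydrofuran-2(3H)-one
Conditions: Dess–Martin periodinane, pyridine, CH2Cl2, 0 °C → rt
Reagents that add atoms: none
Why: Dess–Martin oxidation gives the aldehyde under buffered conditions that spare the TES ether and the lactone.

Step 17
Reactants: 23 iodo aldehyde (name as in step 16)
Product: 24 (4Z)-10-(TBS-oxy)-15-(TBDPS-oxy)-3-hydroxy-8-(TES-oxy)germacra-4,11(13)-dien-12,6-olide (C6, C7, C8, C10 as in the target; both C3 epimers)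
Conditions: CrCl2 (15 equiv), NiCl2 (0.15 equiv), DMSO, rt, slow addition of 23, final 0.003 M
Reagents that add atoms: none
Why: Intramolecular Nozaki–Hiyama–Kishi reaction, in which the alkenylchromium species forms with retention of the Z geometry and adds chemoselectively to the aldehyde, the cis-alkene and cis-lactone acting as turn elements for the ten-membered ring, and the new C3 carbinol centre is removed in step 18.

Step 18
Reactants: 24 macrocyclic allylic alcohol (name as in step 17)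
Product: 25 (4Z)-10-(TBS-oxy)-15-(TBDPS-oxy)-3-oxo-8-(TES-oxy)germacra-4,11(13)-dien-12,6-olide
Conditions: Dess–Martin periodinane, pyridine, CH2Cl2, 0 °C → rt
Reagents that add atoms: none
Why: Dess–Martin oxidation of both allylic alcohol epimers converges on the single cross-conjugated enone.

Step 19
Reactants: 25 (4Z)-10-(TBS-oxy)-15-(TBDPS-oxy)-3-oxo-8-(TES-oxy)germacra-4,11(13)-dien-12,6-olide
Product: 26 (4Z)-10-(TBS-oxy)-15-(TBDPS-oxy)-8-hydroxy-3-oxogermacra-4,11(13)-dien-12,6-olide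
Conditions: PPTS (0.3 equiv), MeOH/CH2Cl2 (1:1), 0 °C → rt
Reagents that add atoms: none
Why: Acid-catalysed methanolysis removes the secondary TES ether far faster than the tertiary TBS or the primary TBDPS ether.

Step 20
Reactants: 26 (4Z)-10-(TBS-oxy)-15-(TBDPS-oxy)-8-hydroxy-3-oxogermacra-4,11(13)-dien-12,6-olide; 27 angelic acid, (2Z)-2-methylbut-2-enoic acid
Product: 29 (4Z)-8-angeloyloxy-10-(TBS-oxy)-15-(TBDPS-oxy)-3-oxogermacra-4,11(13)-dien-12,6-olide, via mixed anhydride 28 (not isolated)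
Conditions: 27 (5 equiv), 2,4,6-trichlorobenzoyl chloride, Et3N, toluene, rt; then 26, 75 °C
Reagents that add atoms: none
Why: Yamaguchi-type esterification through the mixed anhydride without DMAP acylates the hindered secondary alcohol while avoiding angelate-to-tiglate isomerisation, and C8 keeps its configuration because its C–O bond is not broken.

Step 21
Reactants: 29 (4Z)-8-angeloyloxy-10-(TBS-oxy)-15-(TBDPS-oxy)-3-oxogermacra-4,11(13)-dien-12,6-olide
Product: 30 target CNP0181802.1, (4Z,6S,7R,8R,10R)-8-angeloyloxy-10,15-dihydroxy-3-oxogermacra-4,11(13)-dien-12,6-olide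
Conditions: 48 % aq. HF/MeCN (1:10), 0 °C → rt, polypropylene vessel
Reagents that add atoms: none
Why: Fluoride-mediated desilylation under acidic, non-nucleophilic conditions removes both remaining silyl ethers while the angelate, enone and methylene lactone are tolerated.

**Compound list**

1 | (R)-(−)-linalool | C=C[C@](C)(O)CCC=C(C)C | starting material
2 | (3R)-3-(TBS-oxy)-3,7-dimethylocta-1,6-diene | C=C[C@](C)(O[Si](C)(C)C(C)(C)C)CCC=C(C)C | intermediate
3 | (4R)-4-(TBS-oxy)-4-methylhex-5-enal | C=C[C@](C)(O[Si](C)(C)C(C)(C)C)CCC=O | intermediate (not isolated)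
4 | (4R)-4-(TBS-oxy)-4-methylhex-5-en-1-ol | C=C[C@](C)(O[Si](C)(C)C(C)(C)C)CCCO | intermediate
5 | (3R)-3-(TBS-oxy)-6-(PMB-oxy)-3-methylhex-1-ene | C=C[C@](C)(O[Si](C)(C)C(C)(C)C)CCCOCc1ccc(OC)cc1 | intermediate
6 | (4R)-4-(TBS-oxy)-7-(PMB-oxy)-4-methylheptanal | O=CCC[C@](C)(O[Si](C)(C)C(C)(C)C)CCCOCc1ccc(OC)cc1 | intermediate
7 | (2R,4R)-2-(anilinooxy)-4-(TBS-oxy)-7-(PMB-oxy)-4-methylheptanal | O=C[C@H](ONc1ccccc1)C[C@](C)(O[Si](C)(C)C(C)(C)C)CCCOCc1ccc(OC)cc1 | intermediate (not isolated)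
8 | (2R,4R)-2-(anilinooxy)-4-(TBS-oxy)-7-(PMB-oxy)-4-methylheptan-1-ol | OC[C@H](ONc1ccccc1)C[C@](C)(O[Si](C)(C)C(C)(C)C)CCCOCc1ccc(OC)cc1 | intermediate
9 | (2R,4R)-4-(TBS-oxy)-7-(PMB-oxy)-4-methylheptane-1,2-diol | OC[C@H](O)C[C@](C)(O[Si](C)(C)C(C)(C)C)CCCOCc1ccc(OC)cc1 | intermediate
10 | (2R,4R)-4-(TBS-oxy)-7-(PMB-oxy)-4-methyl-1,2-bis(TES-oxy)heptane | CC[Si](CC)(CC)OC[C@H](O[Si](CC)(CC)CC)C[C@](C)(O[Si](C)(C)C(C)(C)C)CCCOCc1ccc(OC)cc1 | intermediate
11 | (2R,4R)-4-(TBS-oxy)-7-(PMB-oxy)-4-methyl-2-(TES-oxy)heptanal | O=C[C@H](O[Si](CC)(CC)CC)C[C@](C)(O[Si](C)(C)C(C)(C)C)CCCOCc1ccc(OC)cc1 | intermediate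
12 | methyl acrylate | C=CC(=O)OC | starting material
13 | methyl (4R,6R)-6-(TBS-oxy)-3-hydroxy-9-(PMB-oxy)-6-methyl-2-methylidene-4-(TES-oxy)nonanoate (both C3 epimers) | C=C(C(=O)OC)C(O)[C@H](O[Si](CC)(CC)CC)C[C@](C)(O[Si](C)(C)C(C)(C)C)CCCOCc1ccc(OC)cc1 | intermediate
14 | methyl (2Z,4R,6R)-2-(bromomethyl)-6-(TBS-oxy)-9-(PMB-oxy)-6-methyl-4-(TES-oxy)non-2-enoate | BrC/C(C(=O)OC)=C\[C@H](O[Si](CC)(CC)CC)C[C@](C)(O[Si](C)(C)C(C)(C)C)CCCOCc1ccc(OC)cc1 | intermediate
15 | but-2-yne-1,4-diol | OCC#CCO | starting material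
16 | 4-(TBDPS-oxy)but-2-yn-1-ol | OCC#CCO[Si](c1ccccc1)(c1ccccc1)C(C)(C)C | intermediate
17 | sodium 2,2-bis(2-methoxyethoxy)-3-[(TBDPS-oxy)methyl]-2,5-dihydro-1,2-oxaalumol-2-uide | [Na+].COCCO[Al-]1(OCCOC)OCC=C1CO[Si](c1ccccc1)(c1ccccc1)C(C)(C)C | intermediate (not isolated)
18 | (2Z)-4-(TBDPS-oxy)-3-iodobut-2-en-1-ol | OC/C=C(/CO[Si](c1ccccc1)(c1ccccc1)C(C)(C)C)I | intermediate
19 | (2Z)-4-(TBDPS-oxy)-3-iodobut-2-enal | O=C/C=C(/CO[Si](c1ccccc1)(c1ccccc1)C(C)(C)C)I | intermediate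
20 | methyl (3S,4R,5Z)-7-(TBDPS-oxy)-4-hydroxy-6-iodo-2-methylidene-3-[(1R,3R)-3-(TBS-oxy)-6-(PMB-oxy)-3-methyl-1-(TES-oxy)hexyl]hept-5-enoate | C=C(C(=O)OC)[C@@H]([C@@H](O)/C=C(/CO[Si](c1ccccc1)(c1ccccc1)C(C)(C)C)I)[C@H](O[Si](CC)(CC)CC)C[C@](C)(O[Si](C)(C)C(C)(C)C)CCCOCc1ccc(OC)cc1 | intermediate (not isolated)
21 | (4S,5R)-4-[(1R,3R)-3-(TBS-oxy)-6-(PMB-oxy)-3-methyl-1-(TES-oxy)hexyl]-5-[(1Z)-3-(TBDPS-oxy)-2-iodoprop-1-en-1-yl]-3-methylidenedihydrofuran-2(3H)-one (4,5-cis) | C=C1C(=O)O[C@@H](/C=C(/CO[Si](c2ccccc2)(c2ccccc2)C(C)(C)C)I)[C@H]1[C@H](O[Si](CC)(CC)CC)C[C@](C)(O[Si](C)(C)C(C)(C)C)CCCOCc1ccc(OC)cc1 | intermediate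
22 | (4S,5R)-4-[(1R,3R)-3-(TBS-oxy)-6-hydroxy-3-methyl-1-(TES-oxy)hexyl]-5-[(1Z)-3-(TBDPS-oxy)-2-iodoprop-1-en-1-yl]-3-methylidenedihydrofuran-2(3H)-one | C=C1C(=O)O[C@@H](/C=C(/CO[Si](c2ccccc2)(c2ccccc2)C(C)(C)C)I)[C@H]1[C@H](O[Si](CC)(CC)CC)C[C@](C)(O[Si](C)(C)C(C)(C)C)CCCO | intermediate
23 | (4S,5R)-4-[(1R,3R)-3-(TBS-oxy)-3-methyl-6-oxo-1-(TES-oxy)hexyl]-5-[(1Z)-3-(TBDPS-oxy)-2-iodoprop-1-en-1-yl]-3-methylidenedihydrofuran-2(3H)-one | C=C1C(=O)O[C@@H](/C=C(/CO[Si](c2ccccc2)(c2ccccc2)C(C)(C)C)I)[C@H]1[C@H](O[Si](CC)(CC)CC)C[C@](C)(O[Si](C)(C)C(C)(C)C)CCC=O | intermediate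
24 | (4Z)-10-(TBS-oxy)-15-(TBDPS-oxy)-3-hydroxy-8-(TES-oxy)germacra-4,11(13)-dien-12,6-olide (C6, C7, C8, C10 as in the target; both C3 epimers) | C=C1C(=O)O[C@H]2/C=C(/CO[Si](c3ccccc3)(c3ccccc3)C(C)(C)C)C(O)CC[C@@](C)(O[Si](C)(C)C(C)(C)C)C[C@@H](O[Si](CC)(CC)CC)[C@@H]12 | intermediate
25 | (4Z)-10-(TBS-oxy)-15-(TBDPS-oxy)-3-oxo-8-(TES-oxy)germacra-4,11(13)-dien-12,6-olide | C=C1C(=O)O[C@H]2/C=C(/CO[Si](c3ccccc3)(c3ccccc3)C(C)(C)C)C(=O)CC[C@@](C)(O[Si](C)(C)C(C)(C)C)C[C@@H](O[Si](CC)(CC)CC)[C@@H]12 | intermediate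
26 | (4Z)-10-(TBS-oxy)-15-(TBDPS-oxy)-8-hydroxy-3-oxogermacra-4,11(13)-dien-12,6-olide | C=C1C(=O)O[C@H]2/C=C(/CO[Si](c3ccccc3)(c3ccccc3)C(C)(C)C)C(=O)CC[C@@](C)(O[Si](C)(C)C(C)(C)C)C[C@@H](O)[C@@H]12 | intermediate
27 | angelic acid, (2Z)-2-methylbut-2-enoic acid | C/C=C(/C)C(=O)O | starting material
28 | (2Z)-2-methylbut-2-enoic 2,4,6-trichlorobenzoic anhydride | C/C=C(/C)C(=O)OC(=O)c1c(Cl)cc(Cl)cc1Cl | intermediate (not isolated)
29 | (4Z)-8-angeloyloxy-10-(TBS-oxy)-15-(TBDPS-oxy)-3-oxogermacra-4,11(13)-dien-12,6-olide | C=C1C(=O)O[C@H]2/C=C(/CO[Si](c3ccccc3)(c3ccccc3)C(C)(C)C)C(=O)CC[C@@](C)(O[Si](C)(C)C(C)(C)C)C[C@@H](OC(=O)/C(C)=C\C)[C@@H]12 | intermediate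
30 | CNP0181802.1, (4Z,6S,7R,8R,10R)-8-angeloyloxy-10,15-dihydroxy-3-oxogermacra-4,11(13)-dien-12,6-olide | C=C1C(=O)O[C@H]2/C=C(/CO)C(=O)CC[C@@](C)(O)C[C@@H](OC(=O)/C(C)=C\C)[C@@H]12 | target

**Step count and risks**

Total: 21 steps. Longest linear sequence: 18 steps (steps 1–10, then 14–21, from (R)-linalool); the enal arm is 3 steps (11–13).

The three steps most likely to fail:

(a) Step 9, the Morita–Baylis–Hillman reaction. The α-silyloxy aldehyde is hindered, so the reaction may be slow, and prolonged amine exposure can epimerise C8 or move the TES group. The fallback sets out from aldehyde 11. It is treated at −78 °C in THF with the lithium enolate of methyl 3-(phenylselanyl)propanoate (made with LiN(i-Pr)2) to give the β-hydroxy selenide F1. Oxidation with H2O2/pyridine in CH2Cl2 at 0 °C and selenoxide syn-elimination then give the same allylic alcohol, so the route is rejoined at 13.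

(b) Step 14, the indium allylation. It must deliver both the 6,7-syn relationship and the correct face at C7, and Wurtz coupling or loss of the allyl geometry would erode either. The fallback sets out from bromide 14. It is converted with B2pin2 and Pd2(dba)3 (cat.) in THF at 50 °C into the isolable, geometrically fixed pinacol allylboronate F2. Uncatalysed thermal allylboration of enal 19 in toluene (rt → 80 °C) proceeds through a tighter six-membered transition state with short B–O bonds. Hydrolytic work-up and the same PPTS treatment lead through 20 back to the route at 21.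

(c) Step 17, the Nozaki–Hiyama–Kishi ring closure. Dimerisation, protodeiodination, or nickel-mediated cyclisation of the alkenyl unit onto the methylene lactone can compete with formation of the ten-membered ring. The fallback closes the ring at C4=C5 by metathesis and sets out from bromide 14.
- Bromide 14 is coupled with acrolein under the step 14 conditions to give the hydroxy ester F3 and, after PPTS, the vinyl lactone F4.
- DDQ then gives the primary alcohol F5, and Dess–Martin periodinane the aldehyde F6.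
- Separately, 2-bromoprop-2-en-1-ol is silylated (TBDPSCl, imidazole) to the bromoallyl silyl ether F7.
- Intermolecular CrCl2/NiCl2 coupling of F7 with F6 in DMSO gives the diene alcohol F8.
- Ring-closing metathesis of F8 with second-generation Grubbs catalyst, (H2IMes)(PCy3)Cl2Ru=CHPh, in toluene at 80 °C and 0.001 M expels ethene and returns to the route at 24.

**Further compounds**

F1 | step 9 | methyl (4R,6R)-6-(TBS-oxy)-3-hydroxy-9-(PMB-oxy)-6-methyl-2-[(phenylselanyl)methyl]-4-(TES-oxy)nonanoate (mixture at C2 and C3) | COC(=O)C(C[Se]c1ccccc1)C(O)[C@H](O[Si](CC)(CC)CC)C[C@](C)(O[Si](C)(C)C(C)(C)C)CCCOCc1ccc(OC)cc1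
F2 | step 14 | methyl (2E,4R,6R)-6-(TBS-oxy)-9-(PMB-oxy)-6-methyl-2-[(4,4,5,5-tetramethyl-1,3,2-dioxaborolan-2-yl)methyl]-4-(TES-oxy)non-2-enoate | CC1(C)OB(C/C(C(=O)OC)=C\[C@H](O[Si](CC)(CC)CC)C[C@](C)(O[Si](C)(C)C(C)(C)C)CCCOCc2ccc(OC)cc2)OC1(C)C
F3 | step 17 | methyl 4-hydroxy-2-methylidene-3-[(1R,3R)-3-(TBS-oxy)-6-(PMB-oxy)-3-methyl-1-(TES-oxy)hexyl]hex-5-enoate (C3 and C4 configured as C7 and C6 of 20) | C=C(C(=O)OC)[C@@H]([C@@H](O)C=C)[C@H](O[Si](CC)(CC)CC)C[C@](C)(O[Si](C)(C)C(C)(C)C)CCCOCc1ccc(OC)cc1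
F4 | step 17 | 4,5-cis-5-ethenyl-4-[(1R,3R)-3-(TBS-oxy)-6-(PMB-oxy)-3-methyl-1-(TES-oxy)hexyl]-3-methylidenedihydrofuran-2(3H)-one (ring centres as in 21) | C=C1C(=O)O[C@@H](C=C)[C@H]1[C@H](O[Si](CC)(CC)CC)C[C@](C)(O[Si](C)(C)C(C)(C)C)CCCOCc1ccc(OC)cc1
F5 | step 17 | 4,5-cis-5-ethenyl-4-[(1R,3R)-3-(TBS-oxy)-6-hydroxy-3-methyl-1-(TES-oxy)hexyl]-3-methylidenedihydrofuran-2(3H)-one | C=C1C(=O)O[C@@H](C=C)[C@H]1[C@H](O[Si](CC)(CC)CC)C[C@](C)(O[Si](C)(C)C(C)(C)C)CCCO
F6 | step 17 | 4,5-cis-5-ethenyl-4-[(1R,3R)-3-(TBS-oxy)-3-methyl-6-oxo-1-(TES-oxy)hexyl]-3-methylidenedihydrofuran-2(3H)-one | C=C1C(=O)O[C@@H](C=C)[C@H]1[C@H](O[Si](CC)(CC)CC)C[C@](C)(O[Si](C)(C)C(C)(C)C)CCC=O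
F7 | step 17 | [(2-bromoprop-2-en-1-yl)oxy](tert-butyl)diphenylsilane | C=C(Br)CO[Si](c1ccccc1)(c1ccccc1)C(C)(C)C
F8 | step 17 | 4,5-cis-5-ethenyl-4-[(1R,3R)-3-(TBS-oxy)-7-[(TBDPS-oxy)methyl]-6-hydroxy-3-methyl-1-(TES-oxy)oct-7-en-1-yl]-3-methylidenedihydrofuran-2(3H)-one (both carbinol epimers) | C=C1C(=O)O[C@@H](C=C)[C@H]1[C@H](O[Si](CC)(CC)CC)C[C@](C)(O[Si](C)(C)C(C)(C)C)CCC(O)C(=C)CO[Si](c1ccccc1)(c1ccccc1)C(C)(C)C
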